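**Retrosynthetic overview**

1. The target comes from the tetracyclic C7 ketone by electron-transfer reduction, and that ketone from a cyclooctadienone by ring-closing metathesis (ring C, C9=C10) and diimide saturation of the two helper alkenes.
2. The cyclooctadienone comes from a bicyclic 2-alkylidene-6-alkenyl-dihydropyran by a Claisen ring expansion that forms C8–C17 and ring B. Enabling feature: in ring B the carbinol C7, the quaternary C8, C17 and the C18–C19 bridge are a hidden γ,δ-unsaturated ketone (O=C7–C8–C17–C18=C19), and C7 and C19 both sit on the ring-A unit C6–C2=C1, so a temporary oxygen bridge C7–O–C19 makes a six-membered allyl vinyl ether.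
3. The dihydropyran comes from anti-iodoetherification and Stille coupling of a propynyl carbinol, itself made by catalyst-controlled vinylzinc addition of a ring-D alkyne (asymmetric Diels–Alder reaction, hydromethylation) to a ring-A enal (from (S)-pulegone by Favorskii contraction and lactone-tethered oxidation of the Z-methyl group).
4. Order of ring formation: A (chiral pool), D (Diels–Alder), temporary pyran, B (Claisen), C (metathesis); the pyran oxygen ends as the C7 hydroxyl.

Key step: step 17

Numbering used in the text: C1 = methyl-bearing alkene carbon; C2 = the other alkene carbon (ring A); C3, C4 = ring-A CH2; C5 = ring-A CH(CH3); C6 = A/B fusion CH; C7 = carbinol; C8 = quaternary C(CH3) next to C7; C9, C10 = ring-C CH2; C11 = quaternary C(CH3) at the C/D fusion; C12, C13 = ring-D CH2; C14 = C(CH3)2; C15 = CH2; C16 = C/D fusion CH; C17 = B/C fusion CH; C18, C19 = ring-B CH2. Ring A = cyclopentane, B = eight-membered ring, C = central cyclohexane, D = gem-dimethylcyclohexane. Locants inside compound names are IUPAC locants.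

Remark (assumption on the chemistry): the enantiomers of the chiral catalysts in steps 10 and 14 are those expected from the accepted transition-state models to give the drawn configurations; if the sense were opposite, the mirror-image catalyst would be used.

**Route**

Step 1
Reactants: 1 (S)-(−)-pulegone
Product: 3 methyl (2S)-2-methyl-5-(propan-2-ylidene)cyclopentane-1-carboxylate (epimers at C1), via pulegone dibromide 2 (not isolated)
Conditions: Br2, Et2O, −10 °C; then NaOMe, MeOH, reflux
Reagents that add atoms: sodium methoxide, [Na+].[O-]C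
Why: Favorskii ring contraction of the dibromide (cyclopropanone from the C6 enolate, methoxide opening, loss of the second bromide to restore the tetrasubstituted alkene) should give the pulegenate; C5 is untouched and the new C6 centre is formed without control, which step 2 corrects.

Step 2
Reactants: 3 methyl pulegenate (epimer mixture)
Product: 5 methyl (1S,2S)-2-methyl-5-(propan-2-ylidene)cyclopentane-1-carboxylate (ester cis to methyl), via lithium dienolate 4 (not isolated)
Conditions: LiN(i-Pr)2, THF, −78 °C; then AcOH in THF, −78 °C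
Reagents that add atoms: none
Why: Kinetic α-protonation of the planar extended enolate (deconjugative dienolate protonation) is expected to occur anti to the adjacent C5 methyl group, which sets C6 with the ester cis to that methyl; any trans ester can be resubmitted.

Step 3
Reactants: 5 cis-methyl pulegenate
Product: 7 methyl (1S,2S)-5-hydroxy-2-methyl-5-(prop-1-en-2-yl)cyclopentane-1-carboxylate (C5 epimers), via allylic hydroperoxide 6 (not isolated)
Conditions: O2, tetraphenylporphyrin (cat.), visible light, CH2Cl2, −20 °C; then PPh3, 0 °C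
Reagents that add atoms: oxygen, O=O
Why: Schenck ene reaction of singlet oxygen: hydrogen abstraction from either methyl gives the same tertiary hydroperoxide at C2 (abstraction at C6 is disfavoured by the ester), and PPh3 reduces it to the alcohol; the C2 configuration is erased in step 4.

Step 4
Reactants: 7 tertiary allylic alcohol
Product: 9 (7S,7aS)-4,7-dimethyl-5,6,7,7a-tetrahydrocyclopenta[c]pyran-1(3H)-one, via primary allylic alcohol 8 (not isolated)
Conditions: Re2O7 (3 mol %), Et2O, 0 °C to rt; then PPTS (cat.), toluene, 60 °C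
Reagents that add atoms: none
Why: Perrhenate-catalysed 1,3-transposition of the allylic alcohol ([3,3] shift of the perrhenate ester) equilibrates 7 with the E and Z primary alcohols, and only the Z isomer (CH2OH cis to C6) can lactonise, so transesterification should drain the mixture into the six-membered lactone and fix the C1=C2 geometry by ring constraint.

Step 5
Reactants: 9 lactone
Product: 10 (7S,7aS)-4,7-dimethyl-1,3,5,6,7,7a-hexahydrocyclopenta[c]pyran-1-ol (anomers)
Conditions: i-Bu2AlH (1.1 equiv), CH2Cl2, −78 °C; Rochelle salt work-up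
Reagents that add atoms: none
Why: Partial reduction of a δ-lactone with i-Bu2AlH stops at the aluminium hemiacetal at low temperature; no base is present, which avoids eliminative ring opening of the β,γ-unsaturated lactone and epimerisation at C6.

Step 6
Reactants: 10 lactol
Product: 11 (Z)-2-[(2R,3S)-2-ethynyl-3-methylcyclopentylidene]propan-1-ol
Conditions: TMSCHN2, n-BuLi (2.5 equiv each), THF, −78 to 0 °C; aq NH4Cl
Reagents that add atoms: (trimethylsilyl)diazomethane, C[Si](C)(C)C=[N+]=[N-]
Why: Colvin homologation: lithiated TMS-diazomethane adds to the hydroxy-aldehyde tautomer of the lactol, Peterson-type elimination gives a diazoalkene that loses N2 and undergoes 1,2-hydrogen shift to the terminal alkyne (C8 is introduced); fast addition at low temperature should preserve C6.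

Step 7
Reactants: 11 terminal alkynol
Product: 12 (Z)-2-[(2R,3S)-3-methyl-2-(prop-1-yn-1-yl)cyclopentylidene]propan-1-ol
Conditions: n-BuLi (2.1 equiv), THF, −78 to −20 °C; MeI (1.05 equiv), DMPU, −20 °C to rt
Reagents that add atoms: iodomethane, CI
Why: C-Methylation of the acetylide in the alkoxide–acetylide dianion is a standard alkynol alkylation (the lithium alkoxide is much less nucleophilic toward MeI) and installs the future C8 methyl group.

Step 8
Reactants: 12 allylic alcohol
Product: 13 (Z)-2-[(2R,3S)-3-methyl-2-(prop-1-yn-1-yl)cyclopentylidene]propanal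
Conditions: MnO2, CH2Cl2, rt
Reagents that add atoms: none
Why: MnO2 oxidises the primary allylic alcohol to the enal under neutral conditions, so the Z geometry of the tetrasubstituted alkene and the C6 centre should survive.

Step 9
Reactants: 14 3-(trimethylsilyl)prop-2-ynal; 15 2-(triphenylphosphoranylidene)propanal
Product: 16 (E)-2-methyl-5-(trimethylsilyl)pent-2-en-4-ynal
Conditions: CH2Cl2, 0 °C to rt
Reagents that add atoms: none
Why: Wittig olefination with the stabilised formyl ylide is E-selective, and the alkynyl aldehyde is more electrophilic than the product enal, so single homologation is expected.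

Step 10
Reactants: 16 enynal; 17 isoprene
Product: 18 (1R,6R)-1,4-dimethyl-6-[(trimethylsilyl)ethynyl]cyclohex-3-ene-1-carbaldehyde (alkynyl cis to the C1 methyl)
Conditions: oxazaborolidinium triflimide from (S)-diphenylprolinol, o-tolylboroxine and HNTf2 (20 mol %), CH2Cl2, −78 to −40 °C
Reagents that add atoms: none
Why: Enantioselective Diels–Alder reaction of an α-substituted enal under cationic oxazaborolidine catalysis: the activated formyl group directs the "para" adduct (methyl on C14), the E geometry of the dienophile is transferred suprafacially to the cis relation of the C11 methyl and the C16 alkynyl group, and the catalyst-controlled face sets C11 and C16 together.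

Step 11
Reactants: 18 aldehyde
Product: 19 {[(1R,6S)-6-ethenyl-3,6-dimethylcyclohex-3-en-1-yl]ethynyl}trimethylsilane
Conditions: Ph3PCH3Br, KN(SiMe3)2, THF, 0 °C to rt
Reagents that add atoms: methyltriphenylphosphonium bromide, C[P+](c1ccccc1)(c1ccccc1)c1ccccc1.[Br-]
Why: Wittig methylenation of the non-enolisable neopentyl aldehyde installs the C11 vinyl group without touching C16.

Step 12
Reactants: 19 diene
Product: 21 {[(1R,2S)-2-ethenyl-2,5,5-trimethylcyclohexyl]ethynyl}trimethylsilane, via sulfonylhydrazide adduct 20 (not isolated)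
Conditions: Fe(acac)3 (cat.), PhSiH3, CH2=NNHSO2C8H17, THF/MeOH, rt; then MeOH, 60 °C
Reagents that add atoms: formaldehyde N-(octane-1-sulfonyl)hydrazone, C=NNS(=O)(=O)CCCCCCCC
Why: Hydromethylation by metal-hydride hydrogen-atom transfer: H is delivered to C13 of the trisubstituted alkene, the tertiary C14 radical adds to the hydrazone, and the adduct loses sulfinate and N2 on warming to leave the gem-dimethyl group; the trisubstituted alkene should react much faster than the hindered vinyl group and the silyl alkyne.

Step 13
Reactants: 21 silyl alkyne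
Product: 22 (1S,2S)-1-ethenyl-2-ethynyl-1,4,4-trimethylcyclohexane
Conditions: K2CO3 (cat.), MeOH, rt
Reagents that add atoms: none
Why: Carbonate-catalysed methanolysis of the alkynyl C–Si bond is a standard protodesilylation.

Step 14
Reactants: 22 terminal alkyne; 13 enal
Product: 25 (1E,3S,4Z)-1-[(1S,2S)-2-ethenyl-2,5,5-trimethylcyclohexyl]-4-[(2R,3S)-3-methyl-2-(prop-1-yn-1-yl)cyclopentylidene]pent-1-en-3-ol, via alkenylborane 23 (not isolated), via alkenylzinc 24 (not isolated)
Conditions: Cy2BH, hexane/toluene, 0 °C to rt; Me2Zn, −78 °C; (−)-MIB (5 mol %); then 13, −30 to 0 °C; aq NH4Cl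
Reagents that add atoms: none
Why: Syn hydroboration of the terminal alkyne (faster than at the neopentyl vinyl group), boron-to-zinc exchange and amino-alcohol-catalysed addition to the aldehyde (Oppolzer–Walsh asymmetric vinylation) form the C18–C19 bond with E geometry; the catalyst-controlled aldehyde face sets C19 (S).

Step 15
Reactants: 25 bis-allylic alcohol
Product: 26 (1E,3S,7S,7aS)-3-{(E)-2-[(1S,2S)-2-ethenyl-2,5,5-trimethylcyclohexyl]ethenyl}-1-(1-iodoethylidene)-4,7-dimethyl-1,3,5,6,7,7a-hexahydrocyclopenta[c]pyran
Conditions: NIS, NaHCO3, MeCN, −20 to 0 °C, dark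
Reagents that add atoms: N-iodosuccinimide, O=C1CCC(=O)N1I
Why: Iodonium-induced 6-exo-dig cyclisation (iodoetherification) of the hydroxy alkyne: anti addition of oxygen and iodine across the propynyl group places iodine on the C6 side and the methyl on the oxygen side, so the C7=C8 geometry is set by mechanism.

Step 16
Reactants: 26 iodo enol ether
Product: 27 (1E,3S,7S,7aS)-1-(but-3-en-2-ylidene)-3-{(E)-2-[(1S,2S)-2-ethenyl-2,5,5-trimethylcyclohexyl]ethenyl}-4,7-dimethyl-1,3,5,6,7,7a-hexahydrocyclopenta[c]pyran
Conditions: Bu3SnCH=CH2, Pd2(dba)3 (2.5 mol %), AsPh3, CuI, DMF, rt; filtration through basic alumina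
Reagents that add atoms: tributyl(vinyl)stannane, C=C[Sn](CCCC)(CCCC)CCCC
Why: Stille coupling of the alkenyl iodide proceeds with retention and should give the tetrasubstituted 2-oxydiene with the vinyl group (future C9) cis to C6 and the methyl cis to oxygen.

Step 17
Reactants: 27 dihydropyran allyl vinyl ether
Product: 28 (3S,3aS,5S,6S,7Z)-5-ethenyl-6-[(1S,2S)-2-ethenyl-2,5,5-trimethylcyclohexyl]-3,5,9-trimethyl-1,2,3,3a,5,6-hexahydro-4H-cyclopenta[8]annulen-4-one
Conditions: toluene (0.01 M), BHT, Et3N (trace), base-washed sealed tube, 100–110 °C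
Reagents that add atoms: none
Why: Thermal Claisen rearrangement ([3,3]-sigmatropic shift) of the allyl vinyl ether C8=C7–O–C19–C18=C17 held in the dihydropyran: the O–C19 bond breaks as C8–C17 forms, the closest precedent being the ring expansion of 2-alkylidene-6-alkenyl-tetrahydropyrans to cyclooct-4-enones. Ring B closes by ring expansion (six-membered cyclic ether to eight-membered carbocycle), the tether C6–C2=C1 between C7 and C19 becoming part of the new ring; because the new C18=C19 bond must be cis in an eight-membered ring, only the chair-like six-centre array with the tether pseudo-axial on C19 is open. C8 (quaternary) is controlled by the enol ether geometry from steps 15 and 16 (methyl on the oxygen side, vinyl on the C6 side), C17 by the E geometry of the C17=C18 alkene (cyclohexyl pseudo-equatorial), and the face common to both by the C19 carbinol configuration (alkenyl cis to H-6), whose chirality is transferred and then erased. The step needs the [3,3] shift to outrun ionisation of the doubly allylic C19–O bond, which strictly neutral, base-buffered conditions should secure, and it needs the other allyl arm (C19–C1=C2) to stay silent, which geometry secures because bonding C8 to C2 would make a four-membered ring. A later Cope shift of the new 1,5-diene would need a boat array, so the temperature is kept at or below 110 °C.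

Step 18
Reactants: 28 cyclooctadienone
Product: 29 tetracyclic triene ketone (rings A–D closed; C7 ketone; C9=C10, cis-C18=C19 and C1=C2 alkenes; C5, C6, C8, C11, C16, C17 as in the target)
Conditions: second-generation Grubbs catalyst (10 mol %), CH2Cl2 (0.005 M), 40 °C
Reagents that add atoms: none
Why: Ring-closing metathesis of the two terminal vinyl groups on C8 and C11 closes the cyclohexene ring C with loss of ethylene; terminal alkenes should initiate far more readily than the hindered internal cis-alkene, the tetrasubstituted alkene is inert, and no stereocentre is formed.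

Step 19
Reactants: 29 triene ketone
Product: 30 tetracyclic C7 ketone (only the C1=C2 alkene left; all carbon stereocentres as in the target)
Conditions: KO2CN=NCO2K, AcOH, MeOH/CH2Cl2, 0 °C to rt (repeated charges)
Reagents that add atoms: none
Why: Diimide transfers H2 concertedly and syn to the two cis-disubstituted alkenes (C9=C10 and C18=C19) without double-bond migration, while the tetrasubstituted C1=C2 alkene and the ketone are inert.

Step 20
Reactants: 30 ketone
Product: 31 target alcohol CNP0399382.1 (5S,6S,7R,8S,11S,16S,17S in the numbering above)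
Conditions: SmI2, H2O, Et3N, THF, 0 °C
Reagents that add atoms: none
Why: Single-electron (ketyl) reduction of the hindered ketone: the ketyl/organosamarium intermediate should relax so that oxygen takes the less encumbered peripheral position before C–H formation on the transannular side, giving the thermodynamically preferred C7 alcohol (R), the opposite of what peripheral hydride delivery is expected to give.

**Compound list**

1 | (S)-(−)-pulegone, (5S)-5-methyl-2-(propan-2-ylidene)cyclohexan-1-one | C[C@H]1CCC(=C(C)C)C(=O)C1 | starting material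
2 | pulegone dibromide, (5S)-2-bromo-2-(2-bromopropan-2-yl)-5-methylcyclohexan-1-one (C2 epimers) | C[C@H]1CCC(Br)(C(C)(C)Br)C(=O)C1 | intermediate
3 | methyl (2S)-2-methyl-5-(propan-2-ylidene)cyclopentane-1-carboxylate (epimers at C1) | CC(C)=C1CC[C@H](C)C1C(=O)OC | intermediate
4 | lithium dienolate of 3 | [Li+].[O-]C(OC)=C1C(=C(C)C)CC[C@@H]1C | intermediate
5 | methyl (1S,2S)-2-methyl-5-(propan-2-ylidene)cyclopentane-1-carboxylate (ester cis to methyl) | CC(C)=C1CC[C@H](C)[C@@H]1C(=O)OC | intermediate
6 | methyl (1S,2S)-5-hydroperoxy-2-methyl-5-(prop-1-en-2-yl)cyclopentane-1-carboxylate (C5 epimers) | C=C(C)C1(OO)CC[C@H](C)[C@@H]1C(=O)OC | intermediate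
7 | methyl (1S,2S)-5-hydroxy-2-methyl-5-(prop-1-en-2-yl)cyclopentane-1-carboxylate (C5 epimers) | C=C(C)C1(O)CC[C@H](C)[C@@H]1C(=O)OC | intermediate
8 | methyl (1S,2S)-5-(1-hydroxypropan-2-ylidene)-2-methylcyclopentane-1-carboxylate (E/Z mixture) | OCC(C)=C1CC[C@H](C)[C@@H]1C(=O)OC | intermediate
9 | (7S,7aS)-4,7-dimethyl-5,6,7,7a-tetrahydrocyclopenta[c]pyran-1(3H)-one | CC1=C2CC[C@H](C)[C@@H]2C(=O)OC1 | intermediate
10 | (7S,7aS)-4,7-dimethyl-1,3,5,6,7,7a-hexahydrocyclopenta[c]pyran-1-ol (anomers) | CC1=C2CC[C@H](C)[C@@H]2C(O)OC1 | intermediate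
11 | (Z)-2-[(2R,3S)-2-ethynyl-3-methylcyclopentylidene]propan-1-ol | OC/C(C)=C1/CC[C@H](C)[C@@H]1C#C | intermediate
12 | (Z)-2-[(2R,3S)-3-methyl-2-(prop-1-yn-1-yl)cyclopentylidene]propan-1-ol | OC/C(C)=C1/CC[C@H](C)[C@@H]1C#CC | intermediate
13 | (Z)-2-[(2R,3S)-3-methyl-2-(prop-1-yn-1-yl)cyclopentylidene]propanal | O=C/C(C)=C1/CC[C@H](C)[C@@H]1C#CC | intermediate
14 | 3-(trimethylsilyl)prop-2-ynal | O=CC#C[Si](C)(C)C | starting material
15 | 2-(triphenylphosphoranylidene)propanal | CC(C=O)=P(c1ccccc1)(c1ccccc1)c1ccccc1 | starting material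
16 | (E)-2-methyl-5-(trimethylsilyl)pent-2-en-4-ynal | O=C/C(C)=C/C#C[Si](C)(C)C | intermediate
17 | isoprene (2-methylbuta-1,3-diene) | C=CC(C)=C | starting material
18 | (1R,6R)-1,4-dimethyl-6-[(trimethylsilyl)ethynyl]cyclohex-3-ene-1-carbaldehyde | O=C[C@]1(C)CC=C(C)C[C@H]1C#C[Si](C)(C)C | intermediate
19 | {[(1R,6S)-6-ethenyl-3,6-dimethylcyclohex-3-en-1-yl]ethynyl}trimethylsilane | C=C[C@]1(C)CC=C(C)C[C@H]1C#C[Si](C)(C)C | intermediate
20 | N'-alkyl octane-1-sulfonohydrazide adduct at C14 of 19 (C14 epimers) | C=C[C@]1(C)CCC(C)(CNNS(=O)(=O)CCCCCCCC)C[C@H]1C#C[Si](C)(C)C | intermediate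
21 | {[(1R,2S)-2-ethenyl-2,5,5-trimethylcyclohexyl]ethynyl}trimethylsilane | C=C[C@]1(C)CCC(C)(C)C[C@H]1C#C[Si](C)(C)C | intermediate
22 | (1S,2S)-1-ethenyl-2-ethynyl-1,4,4-trimethylcyclohexane | C=C[C@]1(C)CCC(C)(C)C[C@H]1C#C | intermediate
23 | dicyclohexyl{(E)-2-[(1S,2S)-2-ethenyl-2,5,5-trimethylcyclohexyl]ethenyl}borane | C=C[C@]1(C)CCC(C)(C)C[C@H]1/C=C/B(C1CCCCC1)C1CCCCC1 | intermediate
24 | {(E)-2-[(1S,2S)-2-ethenyl-2,5,5-trimethylcyclohexyl]ethenyl}(methyl)zinc | C=C[C@]1(C)CCC(C)(C)C[C@H]1/C=C/[Zn]C | intermediate
25 | (1E,3S,4Z)-1-[(1S,2S)-2-ethenyl-2,5,5-trimethylcyclohexyl]-4-[(2R,3S)-3-methyl-2-(prop-1-yn-1-yl)cyclopentylidene]pent-1-en-3-ol | O[C@@H](/C=C/[C@@H]1CC(C)(C)CC[C@@]1(C)C=C)/C(C)=C2/CC[C@H](C)[C@@H]2C#CC | intermediate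
26 | (1E,3S,7S,7aS)-3-{(E)-2-[(1S,2S)-2-ethenyl-2,5,5-trimethylcyclohexyl]ethenyl}-1-(1-iodoethylidene)-4,7-dimethyl-1,3,5,6,7,7a-hexahydrocyclopenta[c]pyran | I/C(C)=C1/O[C@@H](/C=C/[C@@H]3CC(C)(C)CC[C@@]3(C)C=C)C(C)=C2CC[C@H](C)[C@H]12 | intermediate
27 | (1E,3S,7S,7aS)-1-(but-3-en-2-ylidene)-3-{(E)-2-[(1S,2S)-2-ethenyl-2,5,5-trimethylcyclohexyl]ethenyl}-4,7-dimethyl-1,3,5,6,7,7a-hexahydrocyclopenta[c]pyran | C=C/C(C)=C1/O[C@@H](/C=C/[C@@H]3CC(C)(C)CC[C@@]3(C)C=C)C(C)=C2CC[C@H](C)[C@H]12 | intermediate
28 | (3S,3aS,5S,6S,7Z)-5-ethenyl-6-[(1S,2S)-2-ethenyl-2,5,5-trimethylcyclohexyl]-3,5,9-trimethyl-1,2,3,3a,5,6-hexahydro-4H-cyclopenta[8]annulen-4-one | C=C[C@@]1(C)[C@H]([C@@H]3CC(C)(C)CC[C@@]3(C)C=C)/C=C\C(C)=C2\CC[C@H](C)[C@@H]2C1=O | intermediate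
29 | tetracyclic triene ketone: target skeleton with C7 ketone and C9=C10, cis-C18=C19 and C1=C2 alkenes (stereocentres as in the target) | O=C1[C@H]2[C@@H](C)CC/C2=C(C)/C=C\[C@H]2[C@@H]3CC(C)(C)CC[C@@]3(C)C=C[C@]12C | intermediate
30 | tetracyclic ketone: target skeleton with C7 ketone and only the C1=C2 alkene (5S,6S,8S,11S,16S,17S) | O=C1[C@H]2[C@@H](C)CC/C2=C(C)/CC[C@H]2[C@@H]3CC(C)(C)CC[C@@]3(C)CC[C@]12C | intermediate
31 | CNP0399382.1, the (5S,6S,7R,8S,11S,16S,17S) alcohol | C/C1=C2\CC[C@H](C)[C@@H]2[C@@H](O)[C@@]2(C)CC[C@]3(C)CCC(C)(C)C[C@H]3[C@@H]2CC1 | target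

**Step count and risks**

Total step count: 20. Longest linear sequence: 15 (steps 1–8 and 14–20); steps 9–13 are the five-step branch to alkyne 22.

Steps most likely to fail:

Step 3. What may go wrong: loss of regiocontrol in the ene reaction, with hydrogen abstraction from the ring methylene C3 (or from C6) instead of a methyl group, so that oxygen ends on the side-chain carbon. Fallback, setting out from 5 and returning at 9: 5 is treated with hypochlorous acid generated from Ca(OCl)2 and CO2 in CH2Cl2/water at 0 °C. This electrophilic ene-type chlorination runs through a chloronium ion that should open toward the exocyclic carbon (the ester disfavours charge at C2), so only methyl protons can be lost; it gives methyl (1R,2S)-5-chloro-2-methyl-5-(prop-1-en-2-yl)cyclopentane-1-carboxylate F1. Warming F1 with NaI in MeCN (70 °C) should then effect SN2′ displacement by the ester carbonyl oxygen with loss of the O-methyl group as MeI, which gives lactone 9.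

Step 18. What may go wrong: the ruthenium carbene fails to load onto the two neopentyl vinyl groups, or it engages the strained cis-alkene of the cyclooctadiene and opens ring B. Fallback, setting out from 26 and returning at 30: ring C is closed before the [3,3] shift instead of after it. The cyclohexyl vinyl group of 26 is hydroborated with 9-BBN (THF, rt) to the alkylborane F2. Intramolecular B-alkyl Suzuki–Miyaura coupling (Pd(dppf)Cl2, AsPh3, Cs2CO3, DMF/THF/H2O, high dilution, 50 °C) joins C8 to C9 and gives the bridged macrocyclic enol ether F3, in which ring C lacks only the C8–C17 bond. Heating F3 in toluene (up to 110 °C) should trigger the same Claisen shift transannularly and give the tetracyclic cyclooctenone F4, with rings B and C formed together and C9–C10 already saturated. Diimide reduction of the C18=C19 bond under the conditions of step 19 leads to 30.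

Step 20. What may go wrong: poor facial discrimination when the ketyl intermediate is protonated, giving the C7 epimer or a mixture. Fallback, setting out from 30 and returning at 31: 30 is reduced with NaBH4 (MeOH/THF, 0 °C), which is expected to deliver hydride from the periphery and give mainly the 7-epi alcohol F5. The carbinol is then equilibrated by reversible hydride transfer (Meerwein–Ponndorf–Verley/Oppenauer conditions: Al(Oi-Pr)3, i-PrOH, catalytic acetone, toluene, 80 °C), which interconverts the epimers through ketone 30 and should accumulate the more stable alcohol 31.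

Further compounds
F1 | step 3 | methyl (1R,2S)-5-chloro-2-methyl-5-(prop-1-en-2-yl)cyclopentane-1-carboxylate (C5 epimers) | C=C(C)C1(Cl)CC[C@H](C)[C@@H]1C(=O)OC
F2 | step 18 | 9-BBN alkylborane from hydroboration of the cyclohexyl vinyl group of 26 | I/C(C)=C1/O[C@@H](/C=C/[C@@H]3CC(C)(C)CC[C@@]3(C)CCB4C5CCCC4CCC5)C(C)=C2CC[C@H](C)[C@H]12
F3 | step 18 | bridged macrocyclic enol ether (C8–C9 bond closed, ten-membered ring through O, C7, C8, C9, C10, C11, C16, C17, C18, C19) | C4C/C(C)=C1/O[C@@H](/C=C/[C@@H]3CC(C)(C)CC[C@]34C)C(C)=C2CC[C@H](C)[C@H]12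
F4 | step 18 | tetracyclic ketone with cis-C18=C19 and C1=C2 alkenes (C9–C10 saturated) | O=C1[C@H]2[C@@H](C)CC/C2=C(C)/C=C\[C@H]2[C@@H]3CC(C)(C)CC[C@@]3(C)CC[C@]12C
F5 | step 20 | 7-epi-31 (7S alcohol) | O[C@H]1[C@H]2[C@@H](C)CC/C2=C(C)/CC[C@H]2[C@@H]3CC(C)(C)CC[C@@]3(C)CC[C@]12C
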